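**Plan**

- Retrosynthesis: the C4 carbinol is traced back to the flavanone carbonyl (reduction, then inversion). Ring A is cut at C4a–C5 (intramolecular Claisen), ring C at O1–C8a (cyclodehydration), and the chain at C4–C4a (aldol), C8–C8a (γ-acylation) and C8–prenyl (alkylation).
- Forward: prenylated methyl acetoacetate is turned into its (E)-β-methoxy enoate and γ-acetylated. A dianion aldol joins it to a chiral β-silyloxy aldehyde, and oxidation gives the β-diketone. Acid closes ring C first, base then closes and aromatises ring A, and C4 is adjusted last.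
- Enabling feature: ring A carries oxygen on C5, C7 and C8a (phloroglucinol pattern) and is fused to ring C through C4a–C8a. Its six carbons therefore map onto a masked 1,3,5-tricarbonyl chain hung on C8a of a preformed ring C (C8a as the ring C enol ether with O1, C7 as methyl enol ether, C5 as ester).
- Stereochemistry: C2 comes from a reagent-controlled allylboration and is retained because the C2–O bond is never broken. C4 comes from axial hydride delivery (2,4-cis) followed by Mitsunobu inversion (2,4-trans, 4R).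
- Regiochemistry: the prenyl-bearing carbon is bonded to the carbon that already carries O1, so prenyl can only end up at C8.

Key step: step 10

Remark: flavan numbering (O1, C2, C3, C4, C4a, C5–C8, C8a) is used for all intermediates. The side-chain carbon that becomes C8 is carried as an epimer mixture from the γ-acetylated enoate to the key-step precursor; this is assumed to be harmless because that carbon becomes sp2 in ring A.

Step 1
Reactants: 1 methyl acetoacetate; 2 prenyl bromide (1-bromo-3-methylbut-2-ene)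
Product: 3 methyl 7-methyl-3-oxooct-6-enoate
Conditions: NaH, THF, 0 °C; n-BuLi, 0 °C; then 2, 0 °C to rt; aq. HCl work-up
Reagents that add atoms: none
Why: Weiler dianion alkylation, in which the γ-carbanion of the acetoacetate dianion is the more reactive site and should displace bromide from the primary allylic carbon (SN2) while the α-position stays untouched.

Step 2
Reactants: 3 methyl 7-methyl-3-oxooct-6-enoate
Product: 5 methyl (2E)-3-methoxy-7-methylocta-2,6-dienoate, via dimethyl ketal 4 (not isolated)
Conditions: HC(OMe)3, H2SO4 (cat.), MeOH, rt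
Reagents that add atoms: trimethyl orthoformate, COC(OC)OC
Why: acid-catalysed ketalisation and loss of methanol (enol ether formation of a β-keto ester) should give the thermodynamically preferred (E)-β-methoxy enoate, with the methoxy group anti to the ester and the chain carbon cis to it.

Step 3
Reactants: 5 methyl (2E)-3-methoxy-7-methylocta-2,6-dienoate; 6 N-methoxy-N-methylacetamide
Product: 7 methyl (2E)-4-acetyl-3-methoxy-7-methylocta-2,6-dienoate (racemic at C4)
Conditions: LiN(iPr)2 (1.1 equiv), THF, −78 °C; then 6, −78 to −20 °C; AcOH quench at −78 °C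
Reagents that add atoms: none
Why: directed γ-deprotonation of the vinylogous ester (the γ-CH2 lies cis to the ester carbonyl) gives a lithium dienolate that should be acylated at the γ-carbon by the Weinreb amide (vinylogous Claisen acylation), the stable tetrahedral chelate preventing over-addition and proton transfer to the acidic product.

Step 4
Reactants: 8 4-(tert-butyldimethylsilyloxy)benzaldehyde
Product: 10 (1S)-1-[4-(tert-butyldimethylsilyloxy)phenyl]but-3-en-1-ol, via borinate ester 9 (not isolated)
Conditions: (−)-Ipc2BOMe [from (+)-α-pinene], CH2=CHCH2MgBr, Et2O, 0 °C to rt; then 8, −78 °C; HOCH2CH2NH2 work-up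
Reagents that add atoms: allylmagnesium bromide, C=CC[Mg]Br
Why: Brown asymmetric allylboration through a chair six-membered transition state, in which the isopinocampheyl groups derived from (+)-α-pinene direct the allyl group to the Si face of the aldehyde, should set the (S)-carbinol that becomes C2.

Step 5
Reactants: 10 (1S)-1-[4-(tert-butyldimethylsilyloxy)phenyl]but-3-en-1-ol
Product: 11 tert-butyl(dimethyl){4-[(1S)-1-(triethylsilyloxy)but-3-en-1-yl]phenoxy}silane
Conditions: Et3SiCl, imidazole, CH2Cl2, 0 °C to rt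
Reagents that add atoms: chlorotriethylsilane, CC[Si](Cl)(CC)CC
Why: standard O-silylation with imidazole as base should protect the secondary benzylic alcohol without touching the stereocentre.

Step 6
Reactants: 11 tert-butyl(dimethyl){4-[(1S)-1-(triethylsilyloxy)but-3-en-1-yl]phenoxy}silane
Product: 13 (3S)-3-[4-(tert-butyldimethylsilyloxy)phenyl]-3-(triethylsilyloxy)propanal, via ozonide 12 (not isolated)
Conditions: O3, CH2Cl2, −78 °C (stopped at first persistence of ozone); then PPh3, −78 °C to rt
Reagents that add atoms: ozone, [O-][O+]=O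
Why: ozonolysis with reductive work-up should cleave the terminal alkene to the aldehyde, the monosubstituted alkene reacting far faster with ozone than the silyloxy-substituted arene at −78 °C.

Step 7
Reactants: 7 methyl (2E)-4-acetyl-3-methoxy-7-methylocta-2,6-dienoate; 13 (3S)-3-[4-(tert-butyldimethylsilyloxy)phenyl]-3-(triethylsilyloxy)propanal
Product: 14 methyl (2E,9S)-9-[4-(tert-butyldimethylsilyloxy)phenyl]-7-hydroxy-3-methoxy-4-(3-methylbut-2-en-1-yl)-5-oxo-9-(triethylsilyloxy)non-2-enoate (mixture of C4 and C7 epimers)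
Conditions: 7 (1.3 equiv), LiN(iPr)2 (2.6 equiv), THF, −78 to −30 °C, recooled to −78 °C; then 13; AcOH quench at −78 °C
Reagents that add atoms: none
Why: dianion aldol addition in the manner of 1,3-dicarbonyl polyanions, where the first equivalent of base removes the doubly activated C4–H and the second the acetyl methyl proton, so that the last-formed, least stabilised carbanion should add to the aldehyde; the new stereocentres at C4 and C7 are erased later.

Step 8
Reactants: 14 methyl (2E,9S)-9-[4-(tert-butyldimethylsilyloxy)phenyl]-7-hydroxy-3-methoxy-4-(3-methylbut-2-en-1-yl)-5-oxo-9-(triethylsilyloxy)non-2-enoate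
Product: 15 methyl (2E,9S)-9-[4-(tert-butyldimethylsilyloxy)phenyl]-3-methoxy-4-(3-methylbut-2-en-1-yl)-5,7-dioxo-9-(triethylsilyloxy)non-2-enoate (largely enolised; mixture of C4 epimers)
Conditions: Dess–Martin periodinane (1.2 equiv), CH2Cl2, 0 °C to rt
Reagents that add atoms: none
Why: Dess–Martin oxidation of the β-hydroxy ketone under non-basic conditions should give the β-diketone without β-elimination, silyl loss or premature Claisen cyclisation.

Step 9
Reactants: 15 methyl (2E,9S)-9-[4-(tert-butyldimethylsilyloxy)phenyl]-3-methoxy-4-(3-methylbut-2-en-1-yl)-5,7-dioxo-9-(triethylsilyloxy)non-2-enoate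
Product: 17 methyl (2E)-4-[(2S)-2-[4-(tert-butyldimethylsilyloxy)phenyl]-4-oxo-3,4-dihydro-2H-pyran-6-yl]-3-methoxy-7-methylocta-2,6-dienoate (mixture of C4 epimers), via hydroxy diketone 16 (not isolated)
Conditions: TsOH·H2O (cat.), MeOH, 0 °C; then solvent exchange, CF3CO2H, CH2Cl2, 0 °C
Reagents that add atoms: none
Why: acid-catalysed desilylation and cyclodehydration of the δ-hydroxy-β-diketone (6-exo-trig hemiketalisation at the distal carbonyl, then loss of water to the vinylogous ester) should close ring C with the C2–O bond intact, so the (S)-configuration is retained, while the methyl enol ether at C7 keeps the triketide from closing to a γ-pyranone.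

Step 10
Reactants: 17 methyl (2E)-4-[(2S)-2-[4-(tert-butyldimethylsilyloxy)phenyl]-4-oxo-3,4-dihydro-2H-pyran-6-yl]-3-methoxy-7-methylocta-2,6-dienoate
Product: 19 (2S)-2-[4-(tert-butyldimethylsilyloxy)phenyl]-5-hydroxy-7-methoxy-8-(3-methylbut-2-en-1-yl)-2,3-dihydro-4H-chromen-4-one, via keto tautomer 18 (not isolated)
Conditions: LiN(SiMe3)2 (1.3 equiv), THF, −78 to −20 °C; AcOH quench at −78 °C
Reagents that add atoms: none
Why: Proposed new method: LiN(SiMe3)2 should remove the most acidic proton of 17, the side-chain C–H that becomes C8 (γ to the pyranone carbonyl through C8a=C4a and γ to the ester through C7=C6), and the α-carbon C4a of the resulting extended enolate then adds to the ester carbonyl C5, which the (E)-enoate holds cis to C8; loss of methoxide gives keto tautomer 18, whose C4a–H is removed at once so that ring A aromatises to the 5-phenoxide. The closest known reaction type is the biomimetic Claisen (Dieckmann-type) cyclisation and aromatisation of 3,5,7-triketo esters, their enol ethers and pyranone-masked forms to acylphloroglucinols; here the C8a carbonyl is masked as the ring C enol ether instead. Ring A closes by a 6-(enolexo)-exo-trig attack that forms C4a–C5, no stereocentre is created, and C2 lies outside the reacting array. Two selectivities are needed: deprotonation at C8–H and not at C3–H, which the far higher acidity of the doubly vinylogous C8–H should secure under an equilibrating silylamide base (both C8 epimers and any C8a=C8 double-bond isomer give the same anion), and C-acylation at C4a, which geometry secures because only C4a reaches the ester through a six-membered transition state. Since O1 is already bonded to C8a next to the prenyl-bearing carbon, the prenyl group can only end up at C8. Near-stoichiometric base, low temperature and a cold AcOH quench should suppress C3 deprotonation and retro-oxa-Michael opening of ring C, and the phenoxide formed lowers the C3–H acidity of the product.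

Step 11
Reactants: 19 (2S)-2-[4-(tert-butyldimethylsilyloxy)phenyl]-5-hydroxy-7-methoxy-8-(3-methylbut-2-en-1-yl)-2,3-dihydro-4H-chromen-4-one
Product: 20 (2S)-5-(tert-butyldimethylsilyloxy)-2-[4-(tert-butyldimethylsilyloxy)phenyl]-7-methoxy-8-(3-methylbut-2-en-1-yl)-2,3-dihydro-4H-chromen-4-one
Conditions: tBuMe2SiOSO2CF3, 2,6-lutidine, CH2Cl2, −78 to 0 °C
Reagents that add atoms: tert-butyldimethylsilyl trifluoromethanesulfonate, CC(C)(C)[Si](C)(C)OS(=O)(=O)C(F)(F)F
Why: O-silylation with a silyl triflate and a hindered weak base should cap even the hydrogen-bonded peri phenol without base strong enough to open ring C, so that no free phenol sits next to C4 during the later inversion.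

Step 12
Reactants: 20 (2S)-5-(tert-butyldimethylsilyloxy)-2-[4-(tert-butyldimethylsilyloxy)phenyl]-7-methoxy-8-(3-methylbut-2-en-1-yl)-2,3-dihydro-4H-chromen-4-one
Product: 21 (2S,4S)-5-(tert-butyldimethylsilyloxy)-2-[4-(tert-butyldimethylsilyloxy)phenyl]-7-methoxy-8-(3-methylbut-2-en-1-yl)-3,4-dihydro-2H-chromen-4-ol (2,4-cis)
Conditions: NaBH4, MeOH–THF, 0 °C; cold aq. NH4Cl quench
Reagents that add atoms: none
Why: borohydride reduction of the aryl ketone, in which hydride should add axially to the half-chair of ring C (2-aryl equatorial), places the new hydroxyl equatorial and thus cis to the aryl group (4S), as is general for flavanones, and the cold protic medium should not promote silyl transfer from O5 to the new C4 oxygen.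

Step 13
Reactants: 21 (2S,4S)-5-(tert-butyldimethylsilyloxy)-2-[4-(tert-butyldimethylsilyloxy)phenyl]-7-methoxy-8-(3-methylbut-2-en-1-yl)-3,4-dihydro-2H-chromen-4-ol
Product: 22 (2S,4R)-5-(tert-butyldimethylsilyloxy)-2-[4-(tert-butyldimethylsilyloxy)phenyl]-7-methoxy-8-(3-methylbut-2-en-1-yl)-3,4-dihydro-2H-chromen-4-yl 4-nitrobenzoate (2,4-trans)
Conditions: 4-O2NC6H4CO2H, PPh3, iPrO2CN=NCO2iPr, THF, 0 °C to rt
Reagents that add atoms: 4-nitrobenzoic acid, O=C(O)c1ccc(cc1)[N+](=O)[O-]
Why: Mitsunobu esterification should displace the activated equatorial C4 oxygen with inversion (SN2 by carboxylate along the axial trajectory) to give the 4R ester, and any ionisation of this electron-rich benzylic centre would also be captured axially, leading to the same 2,4-trans product.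

Step 14
Reactants: 22 (2S,4R)-5-(tert-butyldimethylsilyloxy)-2-[4-(tert-butyldimethylsilyloxy)phenyl]-7-methoxy-8-(3-methylbut-2-en-1-yl)-3,4-dihydro-2H-chromen-4-yl 4-nitrobenzoate
Product: 23 (2S,4R)-5-(tert-butyldimethylsilyloxy)-2-[4-(tert-butyldimethylsilyloxy)phenyl]-7-methoxy-8-(3-methylbut-2-en-1-yl)-3,4-dihydro-2H-chromen-4-ol (2,4-trans)
Conditions: iBu2AlH (3 equiv), CH2Cl2, −78 °C; aq. potassium sodium tartrate work-up
Reagents that add atoms: none
Why: reductive ester cleavage with iBu2AlH at low temperature should free the C4 alcohol with retention (acyl–oxygen cleavage) while both aryl silyl ethers stay in place, so that no 5-phenoxide can expel the C4 ester as an ortho-quinone methide.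

Step 15
Reactants: 23 (2S,4R)-5-(tert-butyldimethylsilyloxy)-2-[4-(tert-butyldimethylsilyloxy)phenyl]-7-methoxy-8-(3-methylbut-2-en-1-yl)-3,4-dihydro-2H-chromen-4-ol
Product: 24 (2S,4R)-2-(4-hydroxyphenyl)-7-methoxy-8-(3-methylbut-2-en-1-yl)-3,4-dihydro-2H-chromene-4,5-diol (4,5,4'-trihydroxy-7-methoxy-8-prenylflavan)
Conditions: Bu4NF, AcOH (1:1), THF, 0 °C
Reagents that add atoms: none
Why: fluoride-mediated cleavage of the two aryl silyl ethers, buffered with acetic acid so that neither the acid-labile flavan-4-ol nor the base-sensitive 4'-hydroxyflavan skeleton is stressed, should release the target without touching C2 or C4.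

**Compound list**

1 | methyl acetoacetate | COC(=O)CC(C)=O | starting material
2 | prenyl bromide (1-bromo-3-methylbut-2-ene) | CC(C)=CCBr | starting material
3 | methyl 7-methyl-3-oxooct-6-enoate | COC(=O)CC(=O)CCC=C(C)C | intermediate
4 | methyl 3,3-dimethoxy-7-methyloct-6-enoate (dimethyl ketal, not isolated) | COC(=O)CC(OC)(OC)CCC=C(C)C | intermediate
5 | methyl (2E)-3-methoxy-7-methylocta-2,6-dienoate | COC(=O)/C=C(/OC)CCC=C(C)C | intermediate
6 | N-methoxy-N-methylacetamide | CC(=O)N(C)OC | starting material
7 | methyl (2E)-4-acetyl-3-methoxy-7-methylocta-2,6-dienoate (racemic at C4) | COC(=O)/C=C(/OC)C(CC=C(C)C)C(C)=O | intermediate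
8 | 4-(tert-butyldimethylsilyloxy)benzaldehyde | CC(C)(C)[Si](C)(C)Oc1ccc(C=O)cc1 | starting material
9 | (1S)-1-[4-(tert-butyldimethylsilyloxy)phenyl]but-3-en-1-yl diisopinocampheylborinate (isopinocampheyl groups from (+)-α-pinene; borinate ester, not isolated) | C=CC[C@H](OB([C@@H]1C[C@@H]2C[C@H]([C@H]1C)C2(C)C)[C@@H]1C[C@@H]2C[C@H]([C@H]1C)C2(C)C)c1ccc(O[Si](C)(C)C(C)(C)C)cc1 | intermediate
10 | (1S)-1-[4-(tert-butyldimethylsilyloxy)phenyl]but-3-en-1-ol | C=CC[C@H](O)c1ccc(O[Si](C)(C)C(C)(C)C)cc1 | intermediate
11 | tert-butyl(dimethyl){4-[(1S)-1-(triethylsilyloxy)but-3-en-1-yl]phenoxy}silane | C=CC[C@H](O[Si](CC)(CC)CC)c1ccc(O[Si](C)(C)C(C)(C)C)cc1 | intermediate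
12 | 3-{(2S)-2-[4-(tert-butyldimethylsilyloxy)phenyl]-2-(triethylsilyloxy)ethyl}-1,2,4-trioxolane (ozonide, epimers at the trioxolane carbon, not isolated) | C1(OCOO1)C[C@H](O[Si](CC)(CC)CC)c1ccc(O[Si](C)(C)C(C)(C)C)cc1 | intermediate
13 | (3S)-3-[4-(tert-butyldimethylsilyloxy)phenyl]-3-(triethylsilyloxy)propanal | O=CC[C@H](O[Si](CC)(CC)CC)c1ccc(O[Si](C)(C)C(C)(C)C)cc1 | intermediate
14 | methyl (2E,9S)-9-[4-(tert-butyldimethylsilyloxy)phenyl]-7-hydroxy-3-methoxy-4-(3-methylbut-2-en-1-yl)-5-oxo-9-(triethylsilyloxy)non-2-enoate (C4 and C7 epimers) | COC(=O)/C=C(/OC)C(CC=C(C)C)C(=O)CC(O)C[C@H](O[Si](CC)(CC)CC)c1ccc(O[Si](C)(C)C(C)(C)C)cc1 | intermediate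
15 | methyl (2E,9S)-9-[4-(tert-butyldimethylsilyloxy)phenyl]-3-methoxy-4-(3-methylbut-2-en-1-yl)-5,7-dioxo-9-(triethylsilyloxy)non-2-enoate (C4 epimers) | COC(=O)/C=C(/OC)C(CC=C(C)C)C(=O)CC(=O)C[C@H](O[Si](CC)(CC)CC)c1ccc(O[Si](C)(C)C(C)(C)C)cc1 | intermediate
16 | methyl (2E,9S)-9-[4-(tert-butyldimethylsilyloxy)phenyl]-9-hydroxy-3-methoxy-4-(3-methylbut-2-en-1-yl)-5,7-dioxonon-2-enoate (hydroxy diketone, not isolated) | COC(=O)/C=C(/OC)C(CC=C(C)C)C(=O)CC(=O)C[C@H](O)c1ccc(O[Si](C)(C)C(C)(C)C)cc1 | intermediate
17 | methyl (2E)-4-[(2S)-2-[4-(tert-butyldimethylsilyloxy)phenyl]-4-oxo-3,4-dihydro-2H-pyran-6-yl]-3-methoxy-7-methylocta-2,6-dienoate (C4 epimers) | COC(=O)/C=C(/OC)C(CC=C(C)C)C1=CC(=O)C[C@@H](c2ccc(O[Si](C)(C)C(C)(C)C)cc2)O1 | intermediate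
18 | (2S)-2-[4-(tert-butyldimethylsilyloxy)phenyl]-7-methoxy-8-(3-methylbut-2-en-1-yl)-2,3-dihydro-4H-chromene-4,5(4aH)-dione (keto tautomer, not isolated) | COC1=CC(=O)C2C(=O)C[C@@H](c3ccc(O[Si](C)(C)C(C)(C)C)cc3)OC2=C1CC=C(C)C | intermediate
19 | (2S)-2-[4-(tert-butyldimethylsilyloxy)phenyl]-5-hydroxy-7-methoxy-8-(3-methylbut-2-en-1-yl)-2,3-dihydro-4H-chromen-4-one | COc1cc(O)c2c(c1CC=C(C)C)O[C@H](c1ccc(O[Si](C)(C)C(C)(C)C)cc1)CC2=O | intermediate
20 | (2S)-5-(tert-butyldimethylsilyloxy)-2-[4-(tert-butyldimethylsilyloxy)phenyl]-7-methoxy-8-(3-methylbut-2-en-1-yl)-2,3-dihydro-4H-chromen-4-one | COc1cc(O[Si](C)(C)C(C)(C)C)c2c(c1CC=C(C)C)O[C@H](c1ccc(O[Si](C)(C)C(C)(C)C)cc1)CC2=O | intermediate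
21 | (2S,4S)-5-(tert-butyldimethylsilyloxy)-2-[4-(tert-butyldimethylsilyloxy)phenyl]-7-methoxy-8-(3-methylbut-2-en-1-yl)-3,4-dihydro-2H-chromen-4-ol (2,4-cis) | COc1cc(O[Si](C)(C)C(C)(C)C)c2c(c1CC=C(C)C)O[C@H](c1ccc(O[Si](C)(C)C(C)(C)C)cc1)C[C@@H]2O | intermediate
22 | (2S,4R)-5-(tert-butyldimethylsilyloxy)-2-[4-(tert-butyldimethylsilyloxy)phenyl]-7-methoxy-8-(3-methylbut-2-en-1-yl)-3,4-dihydro-2H-chromen-4-yl 4-nitrobenzoate (2,4-trans) | COc1cc(O[Si](C)(C)C(C)(C)C)c2c(c1CC=C(C)C)O[C@H](c1ccc(O[Si](C)(C)C(C)(C)C)cc1)C[C@H]2OC(=O)c1ccc(cc1)[N+](=O)[O-] | intermediate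
23 | (2S,4R)-5-(tert-butyldimethylsilyloxy)-2-[4-(tert-butyldimethylsilyloxy)phenyl]-7-methoxy-8-(3-methylbut-2-en-1-yl)-3,4-dihydro-2H-chromen-4-ol (2,4-trans) | COc1cc(O[Si](C)(C)C(C)(C)C)c2c(c1CC=C(C)C)O[C@H](c1ccc(O[Si](C)(C)C(C)(C)C)cc1)C[C@H]2O | intermediate
24 | (2S,4R)-2-(4-hydroxyphenyl)-7-methoxy-8-(3-methylbut-2-en-1-yl)-3,4-dihydro-2H-chromene-4,5-diol | COc1cc(O)c2c(c1CC=C(C)C)O[C@H](c1ccc(O)cc1)C[C@H]2O | target

**Step count and risks**

Total: 15 steps. Longest linear sequence: 12 steps (steps 1–3 or 4–6, then 7–15).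

Most likely to fail, step 10 (the proposed ring A closure). The process at risk is competing deprotonation at C3 with retro-oxa-Michael opening of ring C (loss of the C2 configuration), or failure of the delocalised enolate to attack the weakly electrophilic β-methoxy enoate ester. The fallback uses known chemistry, sets out from prenyl bromide 2 and comes back at 19. Purchased 5,7-dihydroxychromone would be 7-O-methylated (MeI, K2CO3, acetone), the chelated 5-hydroxyl staying free, to give 5-hydroxy-7-methoxy-4H-chromen-4-one F1. O-Alkylation of the chelated 5-hydroxyl with 2 (K2CO3, DMF) would give 7-methoxy-5-(3-methylbut-2-enyloxy)-4H-chromen-4-one F2. A para-Claisen–Cope rearrangement catalysed by Eu(fod)3 [tris(6,6,7,7,8,8,8-heptafluoro-2,2-dimethyloctane-3,5-dionato)europium] in CHCl3 at 60 °C should move the prenyl group through C6 to C8 and give 5-hydroxy-7-methoxy-8-(3-methylbut-2-enyl)-4H-chromen-4-one F3. Asymmetric conjugate addition of 4-(tert-butyldimethylsilyloxy)phenylboronic acid to the C2=C3 bond of the chromone (Pd(OCOCF3)2, tert-butyl pyridine–oxazoline ligand of the enantiomeric series that leads to the 2S product, NH4PF6, ClCH2CH2Cl–H2O, 60 °C) would then give 19.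

Second, step 7 (dianion aldol). The process at risk is incomplete or unselective second deprotonation, or closure of the mono-enolate oxygen onto the cis ester to a 2-pyranone before the aldehyde is added. The fallback sets out from 13 and comes back at 14; it makes the aldol bond first with a simple amide enolate and then forms the C4–C5 bond of the chain by the same vinylogous acylation as in step 3, so that no dianion of 7 is needed. The lithium enolate of N-methoxy-N-methylacetamide 6 (LiN(iPr)2, THF, −78 °C) would add to 13 to give (5S)-5-[4-(tert-butyldimethylsilyloxy)phenyl]-3-hydroxy-N-methoxy-N-methyl-5-(triethylsilyloxy)pentanamide F4 as a mixture of C3 epimers. Silylation (Me3SiCl, imidazole, CH2Cl2, 0 °C) would give (5S)-5-[4-(tert-butyldimethylsilyloxy)phenyl]-N-methoxy-N-methyl-5-(triethylsilyloxy)-3-(trimethylsilyloxy)pentanamide F5. The lithium dienolate of 5 (LiN(iPr)2, THF, −78 °C) should then be acylated at its γ-carbon by F5, with an AcOH quench at −78 °C, to give methyl (2E,9S)-9-[4-(tert-butyldimethylsilyloxy)phenyl]-3-methoxy-4-(3-methylbut-2-en-1-yl)-5-oxo-9-(triethylsilyloxy)-7-(trimethylsilyloxy)non-2-enoate F6. Brief treatment with citric acid in MeOH at 0 °C should remove only the trimethylsilyl group and return 14.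

Third, step 13 (Mitsunobu inversion). The process at risk is elimination to the flav-3-ene or sluggish substitution at the peri-hindered, strongly activated benzylic centre. The fallback sets out from 21 and comes back at 24, replacing substitution by elimination–addition. Acetylation of 21 (Ac2O, pyridine, DMAP) would give (2S,4S)-5-(tert-butyldimethylsilyloxy)-2-[4-(tert-butyldimethylsilyloxy)phenyl]-7-methoxy-8-(3-methylbut-2-enyl)-3,4-dihydro-2H-chromen-4-yl acetate F7. Bu4NF in wet THF at 0 °C should cleave the 5-O-silyl ether to a phenoxide that expels the neighbouring acetate, giving the ortho-quinone methide (2S)-2-(4-hydroxyphenyl)-7-methoxy-8-(3-methylbut-2-enyl)-2,3-dihydro-5H-chromen-5-one F8 (a known fluoride-triggered process for ortho-silyloxybenzyl acetates). Water should add to C4 of F8 along the axial trajectory, trans to the equatorial 2-aryl group, and with the 4'-silyl ether cleaved in the same operation this would give 24 directly.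

Further compounds
F1 | step 10 | 5-hydroxy-7-methoxy-4H-chromen-4-one | COc1cc(O)c2C(=O)C=COc2c1
F2 | step 10 | 7-methoxy-5-(3-methylbut-2-enyloxy)-4H-chromen-4-one | COc1cc(OCC=C(C)C)c2C(=O)C=COc2c1
F3 | step 10 | 5-hydroxy-7-methoxy-8-(3-methylbut-2-enyl)-4H-chromen-4-one | COc1cc(O)c2C(=O)C=COc2c1CC=C(C)C
F4 | step 7 | (5S)-5-[4-(tert-butyldimethylsilyloxy)phenyl]-3-hydroxy-N-methoxy-N-methyl-5-(triethylsilyloxy)pentanamide (C3 epimers) | CON(C)C(=O)CC(O)C[C@H](O[Si](CC)(CC)CC)c1ccc(O[Si](C)(C)C(C)(C)C)cc1
F5 | step 7 | (5S)-5-[4-(tert-butyldimethylsilyloxy)phenyl]-N-methoxy-N-methyl-5-(triethylsilyloxy)-3-(trimethylsilyloxy)pentanamide (C3 epimers) | CON(C)C(=O)CC(O[Si](C)(C)C)C[C@H](O[Si](CC)(CC)CC)c1ccc(O[Si](C)(C)C(C)(C)C)cc1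
F6 | step 7 | methyl (2E,9S)-9-[4-(tert-butyldimethylsilyloxy)phenyl]-3-methoxy-4-(3-methylbut-2-en-1-yl)-5-oxo-9-(triethylsilyloxy)-7-(trimethylsilyloxy)non-2-enoate (C4 and C7 epimers) | COC(=O)/C=C(/OC)C(CC=C(C)C)C(=O)CC(O[Si](C)(C)C)C[C@H](O[Si](CC)(CC)CC)c1ccc(O[Si](C)(C)C(C)(C)C)cc1
F7 | step 13 | (2S,4S)-5-(tert-butyldimethylsilyloxy)-2-[4-(tert-butyldimethylsilyloxy)phenyl]-7-methoxy-8-(3-methylbut-2-enyl)-3,4-dihydro-2H-chromen-4-yl acetate | COc1cc(O[Si](C)(C)C(C)(C)C)c2c(c1CC=C(C)C)O[C@H](c1ccc(O[Si](C)(C)C(C)(C)C)cc1)C[C@@H]2OC(C)=O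
F8 | step 13 | (2S)-2-(4-hydroxyphenyl)-7-methoxy-8-(3-methylbut-2-enyl)-2,3-dihydro-5H-chromen-5-one (ortho-quinone methide) | COC1=CC(=O)C2=CC[C@@H](c3ccc(O)cc3)OC2=C1CC=C(C)C
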